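At late times the south-east and north-east readings level off, and they end short: at the last reading open intermediate plus target stands at 93.4 % of the substrate charged in the south-east run but at 70.5 % in the north-east run, which holds more partner. So I take reagent, charged at 24 mM, as the limiting reagent, with partner as the substrate's rival for it.

| flask | substrate | partner | reagent | capture agent | remark | time |
|---|---|---|---|---|---|---|
| south-east | 20 mM | 23 mM | 24 mM | 2 mM | run made earlier |  |
| north-east | 20 mM | 70 mM | 24 mM | 2 mM | run made earlier |  |
| east | 24 mM | 30 mM | 24 mM | 2 mM | run made earlier |  |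
| beta | 20 mM | 30.0 mM | 24.0 mM | 2.00 mM |  | 8.0 d |
| delta | 20 mM | 100 mM | 24.0 mM | 2.00 mM |  | 8.0 d |
| gamma | 30 mM | 30.0 mM | 24.0 mM | 2.00 mM |  | 8.0 d |
| epsilon | 30 mM | 100 mM | 24.0 mM | 2.00 mM |  | 8.0 d |

| run | time / d | open intermediate / % | target / % |
|---|---|---|---|
| south-east | 0.417 | 70.4 | 1.6 |
| south-east | 1.04 | 79.4 | 3.9 |
| south-east | 2.08 | 83.2 | 9.4 |
| south-east | 3.00 | 79.3 | 14.3 |
| south-east | 4.00 | 79.0 | 14.5 |
| south-east | 6.00 | 78.1 | 15.3 |
| north-east | 0.417 | 62.2 | 4.3 |
| north-east | 0.833 | 63.3 | 7.3 |
| north-east | 1.25 | 59.2 | 12.6 |
| north-east | 2.08 | 55.0 | 18.4 |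
| north-east | 3.00 | 48.7 | 22.3 |
| north-east | 6.00 | 46.0 | 24.5 |
| east | 0.417 | 65.2 | 0 |
| east | 0.833 | 69.3 | 3.9 |
| east | 1.67 | 72.2 | 5.0 |
| east | 3.00 | 70.9 | 7.0 |
| east | 6.00 | 70.7 | 10.6 |

(each reading ± 1 percentage point)

- what was read earlier has a scatter of 1 percentage point, one standard deviation

- the flasks put in order of amount of open intermediate, in percent of the substrate charged, best first, at 8.0 d (beta / delta / gamma / epsilon)
- the same order at 20 h (beta / delta / gamma / epsilon)
- the amount of open intermediate, in percent of the substrate charged of the flask you put first, at 8.0 d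
- the amount of open intermediate, in percent of the substrate charged of the flask you put last, at 8.0 d

Counting the reagent not found on the substrate side as taken by partner, the last north-east reading gives a selectivity factor of 8.01, a reading with its scatter. I multiply it by charged [substrate] over charged [partner]. For delta this gives 1.60, the flow ratio: how many times faster reagent goes to substrate than to partner at the start.

The south-east run has 6.96 and the north-east run 2.29, so I draw the last reading of open intermediate, with its scatter, as a line in the logarithm of the flow ratio, 29 percentage points per factor e. That puts beta, at 5.34, near 70.4 %, and delta near 35.7 %.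

One number is not enough. Gamma has a higher ratio than beta, 8.01, but if each open intermediate costs one reagent and the capture agent's charge costs as much reagent again, the ceiling of gamma is 73.3 %. The east run tests this: its last reading stands at 77.1 % of its ceiling, and the line says 75.7 %. Ceiling times line gives gamma 60.2 % and epsilon, with the same ceiling, 34.8 %, so this reckoning does not part epsilon from delta.

The forecast says beta > gamma > epsilon > delta at 8.0 d and beta > gamma > delta > epsilon at 20 h, with 73 % and 30 %, on the ground that “More partner therefore lowers the plateau”.

The flasks give beta > gamma > epsilon > delta at 8.0 d: beta 70.6 %, gamma 63.2 %, epsilon 37.0 %, delta 33.6 %. At 20 h they give beta > gamma > delta > epsilon.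

    second intermediate + capture agent → trapped intermediate (k = 0.0220 M⁻¹ s⁻¹)
    second intermediate → side product (k = 1.80 × 10⁻⁶ s⁻¹)
    reagent + partner → second intermediate (k = 3.10 × 10⁻⁴ M⁻¹ s⁻¹)
    open intermediate + second intermediate → target (k = 4.40 × 10⁻⁴ M⁻¹ s⁻¹)
    substrate + reagent → open intermediate (k = 0.00270 M⁻¹ s⁻¹)

From the constants, reagent at the start of delta flows 1.7 times faster to substrate than to partner, beside my 1.60 from the readings. A neighbour of delta has 9.6 mM of reagent, 0.480 equiv. Reagent is not in the flow ratio, so that stays 1.60, while the ceiling falls to 38.0 %, and ceiling times line gives 13.6 %. At 8.0 d the neighbour holds 24.1 % of open intermediate, under its ceiling but above that product, with target at 4.76 %.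

The readings were computed for substances that don't exist; the scatter is artificial.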